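**Retrosynthetic overview**
1. Target 33 ⇐ deacetylation of heptaacetate 32 ⇐ Mizoroki–Heck of aryl chloride 30 with 4-acetoxystyrene; the stilbene is made last, after the methyl ethers have been exchanged for acetates.
2. Each 2-(4-oxyphenyl) group ⇐ decarboxylative arylation of a 3-aryl-2,3-dihydrobenzofuran-2-carboxylic acid (2,3-trans by substrate control).
3. Key C–C disconnection, used twice: C2–C3 of each dihydrobenzofuran ⇐ intermolecular asymmetric Michael addition of diethyl bromomalonate to an o-quinone methide, then ring closure by O-alkylation; this sets C3 (S in unit A, R in unit B).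
4. o-Quinone methide precursors ⇐ aryl Grignard additions to salicylaldehydes 4 and 19; 19 ⇐ ortho-formylation of the guaiacol ring of the first dihydrobenzofuran.
5. Ring order: unit A (the dihydrobenzofuran that will carry the styryl group) first, then unit B (the 7-hydroxy dihydrobenzofuran), stilbene last.

Assumption: the facial sense of the two pseudo-enantiomeric cinchona phase-transfer catalysts in steps 6 and 13 is assigned by analogy, not verified; if a first analytical run shows the opposite sense, the two catalysts are exchanged.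

**Route**

Step 1
Reactants: 1 1-chloro-3,5-dimethoxybenzene
Product: 3 2-chloro-4,6-dimethoxybenzaldehyde, via aryl iminium chloride 2 (not isolated)
Conditions: POCl3, DMF, 0 → 90 °C; aq. NaOAc
Reagents that add atoms: N,N-dimethylformamide CN(C)C=O; water O
Why: Vilsmeier–Haack formylation attacks para to one methoxy group and ortho to the other, the site between the two methoxy groups being more hindered (minor 4-chloro-2,6-dimethoxy isomer removed by crystallisation).

Step 2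
Reactants: 3 2-chloro-4,6-dimethoxybenzaldehyde
Product: 4 2-chloro-6-hydroxy-4-methoxybenzaldehyde
Conditions: BCl3 (1.2 equiv), CH2Cl2, −78 → 0 °C; H2O
Reagents that add atoms: none
Why: Chelation-controlled Lewis acid ether cleavage, in which BCl3 bound to the formyl oxygen removes only the ortho methyl group.

Step 3
Reactants: 5 4-bromo-2-methoxyphenol
Product: 6 1-(benzyloxy)-4-bromo-2-methoxybenzene
Conditions: BnBr, K2CO3, DMF, rt
Reagents that add atoms: benzyl bromide BrCc1ccccc1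
Why: Williamson ether synthesis on a phenoxide.

Step 4
Reactants: 6 1-(benzyloxy)-4-bromo-2-methoxybenzene; 4 2-chloro-6-hydroxy-4-methoxybenzaldehyde
Product: 8 2-{[4-(benzyloxy)-3-methoxyphenyl](hydroxy)methyl}-3-chloro-5-methoxyphenol (racemic), via arylmagnesium bromide 7 (not isolated)
Conditions: 6 (2.3 equiv), Mg, THF, 50 °C; then 4, 0 °C → rt; aq. NH4Cl
Reagents that add atoms: none
Why: Grignard addition to the aldehyde after the first equivalent has deprotonated the phenol; the carbinol centre is racemic and is erased in step 6.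

Step 5
Reactants: 8 o-hydroxybenzhydrol
Product: 9 2-{[4-(benzyloxy)-3-methoxyphenyl](4-methylbenzenesulfonyl)methyl}-3-chloro-5-methoxyphenol (racemic)
Conditions: p-TolSO2Na, HCO2H, CH2Cl2/H2O, rt
Reagents that add atoms: sodium 4-methylbenzenesulfinate Cc1ccc(S(=O)[O-])cc1.[Na+]
Why: SN1 substitution through the strongly stabilised benzhydryl cation, with S-alkylation of sulfinate giving a bench-stable o-quinone methide precursor.

Step 6
Reactants: 9 sulfone; 10 diethyl bromomalonate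
Product: 13 diethyl (3S)-3-[4-(benzyloxy)-3-methoxyphenyl]-4-chloro-6-methoxy-1-benzofuran-2,2(3H)-dicarboxylate, via o-quinone methide 11 (not isolated), via bromomalonate Michael adduct 12 (not isolated)
Conditions: 10 (1.3 equiv), Cs2CO3 (2.5 equiv), N-(9-anthracenylmethyl)cinchoninium chloride (10 mol%), toluene, −20 °C
Reagents that add atoms: none
Why: Base eliminates sulfinate to 11, the bromomalonate enolate ion-paired with the chiral ammonium cation adds to the exocyclic carbon in an intermolecular Michael addition that sets C3 (S), and the phenoxide closes the ring by SN2 displacement of bromide (formal 4+1 annulation).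

Step 7
Reactants: 13 dihydrobenzofuran diester
Product: 15 (2RS,3S)-3-[4-(benzyloxy)-3-methoxyphenyl]-4-chloro-6-methoxy-2,3-dihydro-1-benzofuran-2-carboxylic acid (C2 epimer mixture), via malonic diacid 14 (not isolated)
Conditions: KOH, EtOH/H2O, 60 °C; aq. HCl; then toluene, 100 °C
Reagents that add atoms: potassium hydroxide [K+].[OH-]
Why: Saponification followed by thermal malonic acid decarboxylation; C3 is not acidic and is untouched, and the C2 configuration is irrelevant because C2 becomes a radical in step 8.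

Step 8
Reactants: 15 carboxylic acid; 16 1-iodo-4-methoxybenzene
Product: 17 (2S,3S)-3-[4-(benzyloxy)-3-methoxyphenyl]-4-chloro-6-methoxy-2-(4-methoxyphenyl)-2,3-dihydro-1-benzofuran
Conditions: 16 (1.5 equiv), Ir[dF(CF3)ppy]2(dtbbpy)PF6 (1 mol%), NiCl2·glyme (10 mol%), dtbbpy (15 mol%), Cs2CO3, DMF, blue LEDs, rt
Reagents that add atoms: none
Why: Metallaphotoredox decarboxylative arylation in which the α-oxy C2 radical is coupled by nickel with the aryl iodide on the face away from the C3 aryl group, giving the 2,3-trans (2S) ring from either C2 epimer while the aryl chloride stays inert (any cis epimer removed by chromatography).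

Step 9
Reactants: 17 benzyl ether
Product: 18 4-[(2S,3S)-4-chloro-6-methoxy-2-(4-methoxyphenyl)-2,3-dihydro-1-benzofuran-3-yl]-2-methoxyphenol
Conditions: H2 (1 atm), 5% Pd/C, EtOAc, rt
Reagents that add atoms: none
Why: Hydrogenolysis of the benzyl ether under neutral conditions, which leave the aryl chloride and the hindered cyclic benzylic ether intact.

Step 10
Reactants: 18 phenol
Product: 19 5-[(2S,3S)-4-chloro-6-methoxy-2-(4-methoxyphenyl)-2,3-dihydro-1-benzofuran-3-yl]-2-hydroxy-3-methoxybenzaldehyde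
Conditions: MgCl2, Et3N, (CH2O)n, MeCN, reflux; aq. citric acid
Reagents that add atoms: paraformaldehyde (formaldehyde) C=O
Why: Magnesium phenoxide ortho-formylation (Casiraghi–Skattebøl), which can only occur at the single free position ortho to the hydroxyl group.

Step 11
Reactants: 19 salicylaldehyde; 20 (3,5-dimethoxyphenyl)magnesium chloride
Product: 21 4-[(2S,3S)-4-chloro-6-methoxy-2-(4-methoxyphenyl)-2,3-dihydro-1-benzofuran-3-yl]-2-[(3,5-dimethoxyphenyl)(hydroxy)methyl]-6-methoxyphenol (two carbinol epimers)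
Conditions: 20 (2.5 equiv), THF, −20 → 0 °C; aq. NH4Cl
Reagents that add atoms: none
Why: Grignard addition to the aldehyde of the magnesium phenoxide; the new carbinol centre is erased in step 13.

Step 12
Reactants: 21 o-hydroxybenzhydrol
Product: 22 4-[(2S,3S)-4-chloro-6-methoxy-2-(4-methoxyphenyl)-2,3-dihydro-1-benzofuran-3-yl]-2-[(3,5-dimethoxyphenyl)(4-methylbenzenesulfonyl)methyl]-6-methoxyphenol (two epimers)
Conditions: p-TolSO2Na, HCO2H, CH2Cl2/H2O, rt
Reagents that add atoms: sodium 4-methylbenzenesulfinate Cc1ccc(S(=O)[O-])cc1.[Na+]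
Why: SN1 sulfinate substitution through the o-hydroxybenzyl cation, as in step 5.

Step 13
Reactants: 22 sulfone; 10 diethyl bromomalonate
Product: 25 diethyl (3R)-5-[(2S,3S)-4-chloro-6-methoxy-2-(4-methoxyphenyl)-2,3-dihydro-1-benzofuran-3-yl]-3-(3,5-dimethoxyphenyl)-7-methoxy-1-benzofuran-2,2(3H)-dicarboxylate, via o-quinone methide 23 (not isolated), via bromomalonate Michael adduct 24 (not isolated)
Conditions: 10 (1.3 equiv), Cs2CO3 (2.5 equiv), N-(9-anthracenylmethyl)cinchonidinium chloride (10 mol%), toluene, −20 °C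
Reagents that add atoms: none
Why: The same intermolecular Michael addition and SN2 ring closure with the pseudo-enantiomeric catalyst sets C3 of unit B as R under catalyst control; the minor facial isomer is now a diastereomer and is removed by chromatography.

Step 14
Reactants: 25 diester
Product: 27 (2RS,3R)-5-[(2S,3S)-4-chloro-6-methoxy-2-(4-methoxyphenyl)-2,3-dihydro-1-benzofuran-3-yl]-3-(3,5-dimethoxyphenyl)-7-methoxy-2,3-dihydro-1-benzofuran-2-carboxylic acid (C2 epimer mixture), via malonic diacid 26 (not isolated)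
Conditions: KOH, EtOH/H2O, 60 °C; aq. HCl; then toluene, 100 °C
Reagents that add atoms: potassium hydroxide [K+].[OH-]
Why: Saponification and malonic acid decarboxylation as in step 7, with no acidic stereocentre elsewhere in the molecule.

Step 15
Reactants: 27 carboxylic acid; 16 1-iodo-4-methoxybenzene
Product: 28 (2S,3S)-4-chloro-3-[(2R,3R)-3-(3,5-dimethoxyphenyl)-7-methoxy-2-(4-methoxyphenyl)-2,3-dihydro-1-benzofuran-5-yl]-6-methoxy-2-(4-methoxyphenyl)-2,3-dihydro-1-benzofuran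
Conditions: 16 (1.5 equiv), Ir[dF(CF3)ppy]2(dtbbpy)PF6 (1 mol%), NiCl2·glyme (10 mol%), dtbbpy (15 mol%), Cs2CO3, DMF, blue LEDs, rt
Reagents that add atoms: none
Why: Metallaphotoredox decarboxylative arylation as in step 8, the aryl group entering anti to the C3 aryl group to give the trans (2R,3R) ring of unit B.

Step 16
Reactants: 28 hexamethyl ether
Product: 29 (2S,3S)-4-chloro-3-[(2R,3R)-3-(3,5-dihydroxyphenyl)-7-hydroxy-2-(4-hydroxyphenyl)-2,3-dihydro-1-benzofuran-5-yl]-2-(4-hydroxyphenyl)-2,3-dihydro-1-benzofuran-6-ol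
Conditions: BBr3 (12 equiv), CH2Cl2, −78 → 0 °C; MeOH, then H2O
Reagents that add atoms: none
Why: Exhaustive Lewis acid demethylation done before any alkene is present, so cation–olefin cyclisation is excluded and any C2–O bond opened as a benzylic bromide recloses to the more stable trans ring on work-up (C3 centres untouched).

Step 17
Reactants: 29 hexaphenol
Product: 30 hexaacetate of 29
Conditions: Ac2O, pyridine, DMAP (cat.), rt
Reagents that add atoms: acetic anhydride CC(=O)OC(C)=O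
Why: Nucleophile-catalysed O-acylation gives a stable, chromatographable substrate with no free phenols for the palladium step.

Step 18
Reactants: 30 hexaacetate aryl chloride; 31 4-ethenylphenyl acetate
Product: 32 heptaacetate of the target with (E)-stilbene
Conditions: 31 (2 equiv), Pd2(dba)3 (3 mol%), [HP(t-Bu)3]BF4 (12 mol%), Cy2NMe, 1,4-dioxane, 100 °C
Reagents that add atoms: none
Why: Mizoroki–Heck reaction in which the bulky electron-rich phosphine allows oxidative addition of the aryl chloride and syn β-hydride elimination gives the E-alkene, the acetates being stable to the amine base.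

Step 19
Reactants: 32 heptaacetate
Product: 33 (2S,3S)-3-[(2R,3R)-3-(3,5-dihydroxyphenyl)-7-hydroxy-2-(4-hydroxyphenyl)-2,3-dihydro-1-benzofuran-5-yl]-2-(4-hydroxyphenyl)-4-[(E)-2-(4-hydroxyphenyl)ethenyl]-2,3-dihydro-1-benzofuran-6-ol
Conditions: K2CO3 (cat.), degassed MeOH, 0 °C; AcOH
Reagents that add atoms: none
Why: Base-catalysed transesterification (methanolysis) of the aryl acetates under cold, mild conditions that touch neither the stilbene nor the four stereocentres.

**Compound list**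
1 | 1-chloro-3,5-dimethoxybenzene | COc1cc(Cl)cc(OC)c1 | starting material
2 | N-[(2-chloro-4,6-dimethoxyphenyl)methylidene]-N-methylmethanaminium chloride (not isolated) | C[N+](C)=Cc1c(Cl)cc(OC)cc1OC.[Cl-] | intermediate
3 | 2-chloro-4,6-dimethoxybenzaldehyde | COc1cc(Cl)c(C=O)c(OC)c1 | intermediate
4 | 2-chloro-6-hydroxy-4-methoxybenzaldehyde | COc1cc(O)c(C=O)c(Cl)c1 | intermediate
5 | 4-bromo-2-methoxyphenol | COc1cc(Br)ccc1O | starting material
6 | 1-(benzyloxy)-4-bromo-2-methoxybenzene | COc1cc(Br)ccc1OCc1ccccc1 | intermediate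
7 | [4-(benzyloxy)-3-methoxyphenyl]magnesium bromide (not isolated) | COc1cc([Mg]Br)ccc1OCc1ccccc1 | intermediate
8 | 2-{[4-(benzyloxy)-3-methoxyphenyl](hydroxy)methyl}-3-chloro-5-methoxyphenol (racemic) | COc1cc(O)c(C(O)c2ccc(OCc3ccccc3)c(OC)c2)c(Cl)c1 | intermediate
9 | 2-{[4-(benzyloxy)-3-methoxyphenyl](4-methylbenzenesulfonyl)methyl}-3-chloro-5-methoxyphenol (racemic) | COc1cc(O)c(C(c2ccc(OCc3ccccc3)c(OC)c2)S(=O)(=O)c2ccc(C)cc2)c(Cl)c1 | intermediate
10 | diethyl 2-bromopropanedioate (diethyl bromomalonate) | CCOC(=O)C(Br)C(=O)OCC | starting material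
11 | 6-{[4-(benzyloxy)-3-methoxyphenyl]methylidene}-5-chloro-3-methoxycyclohexa-2,4-dien-1-one (not isolated) | COC1=CC(=O)C(=Cc2ccc(OCc3ccccc3)c(OC)c2)C(Cl)=C1 | intermediate
12 | diethyl 2-bromo-2-{(S)-[4-(benzyloxy)-3-methoxyphenyl](2-chloro-6-hydroxy-4-methoxyphenyl)methyl}propanedioate (not isolated) | CCOC(=O)C(Br)(C(=O)OCC)[C@@H](c1ccc(OCc2ccccc2)c(OC)c1)c1c(O)cc(OC)cc1Cl | intermediate
13 | diethyl (3S)-3-[4-(benzyloxy)-3-methoxyphenyl]-4-chloro-6-methoxy-1-benzofuran-2,2(3H)-dicarboxylate | CCOC(=O)C1(C(=O)OCC)Oc2cc(OC)cc(Cl)c2[C@@H]1c1ccc(OCc2ccccc2)c(OC)c1 | intermediate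
14 | (3S)-3-[4-(benzyloxy)-3-methoxyphenyl]-4-chloro-6-methoxy-1-benzofuran-2,2(3H)-dicarboxylic acid (not isolated) | OC(=O)C1(C(=O)O)Oc2cc(OC)cc(Cl)c2[C@@H]1c1ccc(OCc2ccccc2)c(OC)c1 | intermediate
15 | (2RS,3S)-3-[4-(benzyloxy)-3-methoxyphenyl]-4-chloro-6-methoxy-2,3-dihydro-1-benzofuran-2-carboxylic acid (C2 epimer mixture, C2 left undefined) | OC(=O)C1Oc2cc(OC)cc(Cl)c2[C@@H]1c1ccc(OCc2ccccc2)c(OC)c1 | intermediate
16 | 1-iodo-4-methoxybenzene | COc1ccc(I)cc1 | starting material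
17 | (2S,3S)-3-[4-(benzyloxy)-3-methoxyphenyl]-4-chloro-6-methoxy-2-(4-methoxyphenyl)-2,3-dihydro-1-benzofuran | COc1ccc([C@H]2Oc3cc(OC)cc(Cl)c3[C@@H]2c2ccc(OCc3ccccc3)c(OC)c2)cc1 | intermediate
18 | 4-[(2S,3S)-4-chloro-6-methoxy-2-(4-methoxyphenyl)-2,3-dihydro-1-benzofuran-3-yl]-2-methoxyphenol | COc1ccc([C@H]2Oc3cc(OC)cc(Cl)c3[C@@H]2c2ccc(O)c(OC)c2)cc1 | intermediate
19 | 5-[(2S,3S)-4-chloro-6-methoxy-2-(4-methoxyphenyl)-2,3-dihydro-1-benzofuran-3-yl]-2-hydroxy-3-methoxybenzaldehyde | COc1ccc([C@H]2Oc3cc(OC)cc(Cl)c3[C@@H]2c2cc(C=O)c(O)c(OC)c2)cc1 | intermediate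
20 | (3,5-dimethoxyphenyl)magnesium chloride (commercial THF solution) | COc1cc(OC)cc([Mg]Cl)c1 | starting material
21 | 4-[(2S,3S)-4-chloro-6-methoxy-2-(4-methoxyphenyl)-2,3-dihydro-1-benzofuran-3-yl]-2-[(3,5-dimethoxyphenyl)(hydroxy)methyl]-6-methoxyphenol (two carbinol epimers) | COc1ccc([C@H]2Oc3cc(OC)cc(Cl)c3[C@@H]2c2cc(C(O)c3cc(OC)cc(OC)c3)c(O)c(OC)c2)cc1 | intermediate
22 | 4-[(2S,3S)-4-chloro-6-methoxy-2-(4-methoxyphenyl)-2,3-dihydro-1-benzofuran-3-yl]-2-[(3,5-dimethoxyphenyl)(4-methylbenzenesulfonyl)methyl]-6-methoxyphenol (two epimers) | COc1ccc([C@H]2Oc3cc(OC)cc(Cl)c3[C@@H]2c2cc(C(c3cc(OC)cc(OC)c3)S(=O)(=O)c3ccc(C)cc3)c(O)c(OC)c2)cc1 | intermediate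
23 | 4-[(2S,3S)-4-chloro-6-methoxy-2-(4-methoxyphenyl)-2,3-dihydro-1-benzofuran-3-yl]-6-[(3,5-dimethoxyphenyl)methylidene]-2-methoxycyclohexa-2,4-dien-1-one (not isolated) | COc1ccc([C@H]2Oc3cc(OC)cc(Cl)c3[C@@H]2C2=CC(=Cc3cc(OC)cc(OC)c3)C(=O)C(OC)=C2)cc1 | intermediate
24 | diethyl 2-bromo-2-[(R)-{5-[(2S,3S)-4-chloro-6-methoxy-2-(4-methoxyphenyl)-2,3-dihydro-1-benzofuran-3-yl]-2-hydroxy-3-methoxyphenyl}(3,5-dimethoxyphenyl)methyl]propanedioate (not isolated) | COc1ccc([C@H]2Oc3cc(OC)cc(Cl)c3[C@@H]2c2cc([C@@H](c3cc(OC)cc(OC)c3)C(Br)(C(=O)OCC)C(=O)OCC)c(O)c(OC)c2)cc1 | intermediate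
25 | diethyl (3R)-5-[(2S,3S)-4-chloro-6-methoxy-2-(4-methoxyphenyl)-2,3-dihydro-1-benzofuran-3-yl]-3-(3,5-dimethoxyphenyl)-7-methoxy-1-benzofuran-2,2(3H)-dicarboxylate | COc1ccc([C@H]2Oc3cc(OC)cc(Cl)c3[C@@H]2c2cc(OC)c3c(c2)[C@@H](c2cc(OC)cc(OC)c2)C(C(=O)OCC)(C(=O)OCC)O3)cc1 | intermediate
26 | (3R)-5-[(2S,3S)-4-chloro-6-methoxy-2-(4-methoxyphenyl)-2,3-dihydro-1-benzofuran-3-yl]-3-(3,5-dimethoxyphenyl)-7-methoxy-1-benzofuran-2,2(3H)-dicarboxylic acid (not isolated) | COc1ccc([C@H]2Oc3cc(OC)cc(Cl)c3[C@@H]2c2cc(OC)c3c(c2)[C@@H](c2cc(OC)cc(OC)c2)C(C(=O)O)(C(=O)O)O3)cc1 | intermediate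
27 | (2RS,3R)-5-[(2S,3S)-4-chloro-6-methoxy-2-(4-methoxyphenyl)-2,3-dihydro-1-benzofuran-3-yl]-3-(3,5-dimethoxyphenyl)-7-methoxy-2,3-dihydro-1-benzofuran-2-carboxylic acid (C2 epimer mixture, C2 left undefined) | COc1ccc([C@H]2Oc3cc(OC)cc(Cl)c3[C@@H]2c2cc(OC)c3c(c2)[C@@H](c2cc(OC)cc(OC)c2)C(C(=O)O)O3)cc1 | intermediate
28 | (2S,3S)-4-chloro-3-[(2R,3R)-3-(3,5-dimethoxyphenyl)-7-methoxy-2-(4-methoxyphenyl)-2,3-dihydro-1-benzofuran-5-yl]-6-methoxy-2-(4-methoxyphenyl)-2,3-dihydro-1-benzofuran | COc1ccc([C@H]2Oc3cc(OC)cc(Cl)c3[C@@H]2c2cc(OC)c3c(c2)[C@@H](c2cc(OC)cc(OC)c2)[C@H](c2ccc(OC)cc2)O3)cc1 | intermediate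
29 | (2S,3S)-4-chloro-3-[(2R,3R)-3-(3,5-dihydroxyphenyl)-7-hydroxy-2-(4-hydroxyphenyl)-2,3-dihydro-1-benzofuran-5-yl]-2-(4-hydroxyphenyl)-2,3-dihydro-1-benzofuran-6-ol | Oc1ccc([C@H]2Oc3cc(O)cc(Cl)c3[C@@H]2c2cc(O)c3c(c2)[C@@H](c2cc(O)cc(O)c2)[C@H](c2ccc(O)cc2)O3)cc1 | intermediate
30 | hexaacetate of 29 (all six phenols as acetates) | CC(=O)Oc1ccc([C@H]2Oc3cc(OC(C)=O)cc(Cl)c3[C@@H]2c2cc(OC(C)=O)c3c(c2)[C@@H](c2cc(OC(C)=O)cc(OC(C)=O)c2)[C@H](c2ccc(OC(C)=O)cc2)O3)cc1 | intermediate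
31 | 4-ethenylphenyl acetate (4-acetoxystyrene) | CC(=O)Oc1ccc(C=C)cc1 | starting material
32 | heptaacetate of 33 (all seven phenols as acetates, E-stilbene) | CC(=O)Oc1ccc(/C=C/c2cc(OC(C)=O)cc3c2[C@H](c2cc(OC(C)=O)c4c(c2)[C@@H](c2cc(OC(C)=O)cc(OC(C)=O)c2)[C@H](c2ccc(OC(C)=O)cc2)O4)[C@@H](c2ccc(OC(C)=O)cc2)O3)cc1 | intermediate
33 | (2S,3S)-3-[(2R,3R)-3-(3,5-dihydroxyphenyl)-7-hydroxy-2-(4-hydroxyphenyl)-2,3-dihydro-1-benzofuran-5-yl]-2-(4-hydroxyphenyl)-4-[(E)-2-(4-hydroxyphenyl)ethenyl]-2,3-dihydro-1-benzofuran-6-ol | Oc1ccc(/C=C/c2cc(O)cc3c2[C@H](c2cc(O)c4c(c2)[C@@H](c2cc(O)cc(O)c2)[C@H](c2ccc(O)cc2)O4)[C@@H](c2ccc(O)cc2)O3)cc1 | target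

**Totals**
Total step count: 19. Longest linear sequence: 18 steps (from 1 through steps 1, 2 and 4–19; step 3 is the side branch).

**Three steps most likely to fail**

Step 6. The o-quinone methide is flanked by chlorine, so the asymmetric annulation may give low ee or conversion. Fallback: set out from 9 and run the same Michael addition and ring closure with 10 under achiral phase transfer (Bu4NBr, Cs2CO3, CH2Cl2, rt to 40 °C, where higher temperature is affordable). This passes through racemic diethyl 2-bromo-2-{[4-(benzyloxy)-3-methoxyphenyl](2-chloro-6-hydroxy-4-methoxyphenyl)methyl}propanedioate F1 to racemic diethyl 3-[4-(benzyloxy)-3-methoxyphenyl]-4-chloro-6-methoxy-1-benzofuran-2,2(3H)-dicarboxylate F2. F2 is resolved by preparative SFC on a chiral stationary phase; its (S)-enantiomer is 13, where the route is rejoined.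

Step 15. The acid is large and the C2 radical is hindered, so the photoredox coupling may stall or give mainly protodecarboxylation. Fallback: set out from 27 and activate it with N-hydroxyphthalimide, N,N'-diisopropylcarbodiimide and DMAP (cat.) in CH2Cl2 to the redox-active ester 1,3-dioxoisoindolin-2-yl (2RS,3R)-5-[(2S,3S)-4-chloro-6-methoxy-2-(4-methoxyphenyl)-2,3-dihydro-1-benzofuran-3-yl]-3-(3,5-dimethoxyphenyl)-7-methoxy-2,3-dihydro-1-benzofuran-2-carboxylate F3. F3 is then coupled thermally with commercial (4-methoxyphenyl)zinc iodide (NiCl2·glyme, dtbbpy, THF/DMF, rt) in a decarboxylative Negishi-type arylation, again trans-selective, and the route is rejoined at 28.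

Step 18. The aryl chloride is hindered and electron-rich, so the Heck reaction may be slow. Fallback: make 4-[(E)-2-(4,4,5,5-tetramethyl-1,3,2-dioxaborolan-2-yl)ethenyl]phenyl acetate F4 from 31 and vinylboronic acid pinacol ester by cross-metathesis (second-generation Grubbs catalyst RuCl2(=CHPh)(H2IMes)(PCy3), CH2Cl2, 40 °C). Then set out from hexaphenol 29 and couple it with F4 by Suzuki–Miyaura reaction (Pd(OAc)2, XPhos, K3PO4, degassed 1,4-dioxane/H2O, 80 °C). The aryl acetate of F4 is cleaved by the aqueous base in the same flask, so the route is rejoined directly at 33, skipping steps 17–19.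

**Further compounds**
F1 | step 6 | racemic diethyl 2-bromo-2-{[4-(benzyloxy)-3-methoxyphenyl](2-chloro-6-hydroxy-4-methoxyphenyl)methyl}propanedioate (not isolated) | CCOC(=O)C(Br)(C(=O)OCC)C(c1ccc(OCc2ccccc2)c(OC)c1)c1c(O)cc(OC)cc1Cl
F2 | step 6 | racemic diethyl 3-[4-(benzyloxy)-3-methoxyphenyl]-4-chloro-6-methoxy-1-benzofuran-2,2(3H)-dicarboxylate | CCOC(=O)C1(C(=O)OCC)Oc2cc(OC)cc(Cl)c2C1c1ccc(OCc2ccccc2)c(OC)c1
F3 | step 15 | 1,3-dioxoisoindolin-2-yl (2RS,3R)-5-[(2S,3S)-4-chloro-6-methoxy-2-(4-methoxyphenyl)-2,3-dihydro-1-benzofuran-3-yl]-3-(3,5-dimethoxyphenyl)-7-methoxy-2,3-dihydro-1-benzofuran-2-carboxylate | COc1ccc([C@H]2Oc3cc(OC)cc(Cl)c3[C@@H]2c2cc(OC)c3c(c2)[C@@H](c2cc(OC)cc(OC)c2)C(C(=O)ON2C(=O)c4ccccc4C2=O)O3)cc1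
F4 | step 18 | 4-[(E)-2-(4,4,5,5-tetramethyl-1,3,2-dioxaborolan-2-yl)ethenyl]phenyl acetate | CC(=O)Oc1ccc(/C=C/B2OC(C)(C)C(C)(C)O2)cc1
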